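Autumn keeps 79.6% of its L at 8.00 min and dawn 77.7% at 8.00 min, although dawn was charged with 31 mM of L and autumn with 6.4 mM. L therefore falls pseudo-first-order, at 0.0285 /min in autumn and 0.0315 /min in dawn.

all flasks: J 1.2 mM
- autumn: L 6.4 mM; run made earlier
- dawn: L 31 mM; run made earlier
- ochre: L 20 mM; time 12 min
- violet: L 5.0 mM; time 12 min

| run | time / min | G / % | L / % |
|---|---|---|---|
| autumn | 1.33 | 5.4 | 96.5 |
| autumn | 3.00 | 9.1 | 90.1 |
| autumn | 4.00 | 12.1 | 91.2 |
| autumn | 6.00 | 16.6 | 83.7 |
| autumn | 8.00 | 21.3 | 79.6 |
| dawn | 0.500 | 1.7 | 98.6 |
| dawn | 1.50 | 5.4 | 96.1 |
| dawn | 3.00 | 8.3 | 91.5 |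
| dawn | 5.00 | 13.9 | 84.4 |
| dawn | 6.00 | 18.9 | 79.7 |
| dawn | 8.00 | 24.1 | 77.7 |

(readings scatter by 1 percentage point)

* which of the two ends with the longer chains by the average number of monomer units in a chain (chains begun, living or dead) ("neither" if they lie within 10%) (ochre / violet / neither)
* average number of monomer units in a chain (chains begun, living or dead) at the end, ochre
* average number of monomer units in a chain (chains begun, living or dead) at the end, violet

- the average divides the monomer in chains by the number of chains begun, living and dead together
- on the list of suspects stand: L + J -> Q + G; J -> X; L + Q -> G + Q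
- the earlier runs do not show the number of chains; that part of a forecast is a guess

Dividing the autumn pace, the one read nearest to violet, by the 1.2 mM of J and Q together gives the start constant 0.0238 /mM/min, the chance per minute and per mM of L that one J begins a chain. Its product with L and time is the exposure of a J, and the part of J started is one minus the exponential of minus the exposure. At the asked time the two paces put the conversion at 29.0% and 31.5%.

The lower conversion with exposure at charged L overstates chains, and so bounds the length from below. The higher conversion with exposure at the L left gives the high end of a reckoned range, an estimate and no bound, which leaves J → X out. This reckoning puts ochre between 4.85 and 5.36, and violet between 1.59 and 2.11, so ochre is expected to end longer. The forecast, ochre with 5.2 and 1.8, lies inside both brackets and holds that “Initiation is therefore slow”.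

    L + J → Q + G (k = 24.0 /M/min)
    J → X (k = 0.0280 /min)
    L + Q → G + Q, rate k3*[Q]*[L] (k = 31.0 /M/min)

Ochre ends longer, at 5.96, above its bracket, and violet reaches 1.98, inside its own. The charge of L is the main reason for the gap: violet given ochre's L reaches 5.96. Exposure at the mean of charged and simulated L, with J → X added at 0.028 /min, leaves 21.2% of the J in violet, against 21% simulated. In a neighbour flask with 2.0 mM of L, the same sum leaves 43.7% against 44%, and its chains average 1.36.

(All runs are simulated with made-up constants, and the scatter is random.)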